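The plan opens the C4–C5 bond of ring A and the C9–C10 bond of ring B, which returns the target to an open C30 chain. The feature exploited is the C7=C8 alkene of ring B next to the C9 stereocentre: an SE2' reaction of a C8=C9 allylsilane silylated at C7 deposits its unsaturation precisely there. One Lewis-acid step should therefore close both rings and relay chirality from a sacrificial C7–Si stereocentre to C5, C9 and C10. It should also fix the alkene and halt the cascade before the side-chain triene reacts. The precursor is an all-E 2,3-dihydrosqualene with a tertiary methyl ether at C4 and an (R)-dimethylphenylsilyl group at C7, joined at C7–C8 by Zweifel olefination.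

Key step: step 10

Remark on the chemistry: polypodane numbering is used throughout (C4 = gem-dimethyl carbon, C5/C10 = ring fusion, C9 = chain-bearing ring carbon, C11 = first side-chain carbon). In this numbering the target is (5S,9S,10S), with 10β-methyl, 5α-H and an equatorial 9β chain. Cations 28 and 29 are written without their chlorotitanate counter-ion.

Step 1
Reactants: 1 methyl hex-5-ynoate
Product: 3 2-methylhept-6-yn-2-ol, via hept-6-yn-2-one 2 (not isolated)
Conditions: MeMgBr (3.3 equiv), THF, 0 °C → rt; aq. NH4Cl
Reagents that add atoms: methylmagnesium bromide, C[Mg]Br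
Why: Double Grignard addition to an ester: acyl substitution gives ketone 2, which is more electrophilic than 1 and takes up the second methyl at once, while the third equivalent only removes the alkyne C–H proton, which returns on quench.

Step 2
Reactants: 3 2-methylhept-6-yn-2-ol
Product: 4 6-methoxy-6-methylhept-1-yne
Conditions: NaH (1.2 equiv), MeI (3 equiv), THF, 0 → 40 °C
Reagents that add atoms: iodomethane, CI
Why: Williamson ether synthesis: in THF the hydride removes the O–H proton in preference to the far less acidic alkyne C–H, and unhindered MeI alkylates even a tertiary alkoxide, installing the methoxy group that later leaves from C4.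

Step 3
Reactants: 4 6-methoxy-6-methylhept-1-yne; 5 oxirane
Product: 8 (E)-8-methoxy-4,8-dimethylnon-3-en-1-ol, via alkenyldimethylalane 6 (not isolated), via lithium alkenylalanate 7 (not isolated)
Conditions: Me3Al (3 equiv), Cp2ZrCl2 (20 mol%), CH2Cl2, 0 °C → rt; evaporate excess Me3Al, hexane; n-BuLi, THF, 0 °C; oxirane (excess), 0 °C → rt; aq. potassium sodium tartrate
Reagents that add atoms: trimethylaluminium, C[Al](C)C
Why: Negishi carboalumination adds methyl and aluminium syn across the alkyne with aluminium at the terminus (6), which fixes the E geometry of the future C5=C10 alkene, and n-BuLi converts 6 into the more nucleophilic alanate 7, which opens oxirane with retention of alkene geometry, while the tertiary ether only ties up one extra equivalent of the weak Lewis acid Me3Al.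

Step 4
Reactants: 8 (E)-8-methoxy-4,8-dimethylnon-3-en-1-ol
Product: 9 (E)-8-methoxy-4,8-dimethylnon-3-en-1-yl N,N-diisopropylcarbamate
Conditions: NaH, i-Pr2NCOCl, THF, 0 °C → reflux
Reagents that add atoms: N,N-diisopropylcarbamoyl chloride, CC(C)N(C(C)C)C(=O)Cl
Why: Carbamoylation (nucleophilic acyl substitution) of the primary alcohol gives the hindered Hoppe-type carbamate, whose carbonyl resists attack by s-BuLi and directs the next deprotonation to C7.

Step 5
Reactants: 9 (E)-8-methoxy-4,8-dimethylnon-3-en-1-yl N,N-diisopropylcarbamate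
Product: 12 (S)-α-(dimethylphenylsilyl) pinacol boronic ester of the C11 fragment, via (R)-lithiated carbamate 10 (not isolated), via silylboronate ate complex 11 (not isolated)
Conditions: s-BuLi (1.3 equiv), (+)-sparteine (1.3 equiv), Et2O, −78 °C, 5 h; PhMe2Si–Bpin (1.5 equiv), −78 °C; then warm to rt, 16 h
Reagents that add atoms: 2-(dimethylphenylsilyl)-4,4,5,5-tetramethyl-1,3,2-dioxaborolane, C[Si](C)(c1ccccc1)B1OC(C)(C)C(C)(C)O1
Why: Hoppe deprotonation followed by lithiation–borylation with a silylboronate: s-BuLi/(+)-sparteine removes the pro-R hydrogen next to oxygen to give configurationally stable (R)-10, boron is taken up with retention (11), and silicon then migrates from boron to carbon antiperiplanar to the departing carbamate (Matteson-type 1,2-shift), inverting C7 to the (S)-boronic ester.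

Step 6
Reactants: 13 (2E,6E)-farnesyl bromide; 14 tert-butyl acetate
Product: 16 tert-butyl (4E,8E)-5,9,13-trimethyltetradeca-4,8,12-trienoate, via lithium enolate 15 (not isolated)
Conditions: 14 (1.5 equiv), LiN(i-Pr)2 (commercial solution, 1.5 equiv), THF, −78 °C; then 13, −78 → 0 °C
Reagents that add atoms: none
Why: Ester enolate alkylation: enolate 15 displaces the primary allylic bromide by SN2 at the unhindered CH2 terminus, the tert-butyl group suppresses Claisen self-condensation, and the two E alkenes of 13 take no part.

Step 7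
Reactants: 16 tert-butyl (4E,8E)-5,9,13-trimethyltetradeca-4,8,12-trienoate
Product: 18 (4E,8E)-5,9,13-trimethyltetradeca-4,8,12-trienal, via aluminium hemiacetal 17 (not isolated)
Conditions: i-Bu2AlH (1.2 equiv), CH2Cl2, −78 °C; MeOH at −78 °C, then aq. potassium sodium tartrate
Reagents that add atoms: none
Why: Partial reduction of an ester by a single hydride transfer: the crowded aluminium hemiacetal 17 persists at −78 °C and releases the aldehyde only on quench, when no hydride is left.

Step 8
Reactants: 18 (4E,8E)-5,9,13-trimethyltetradeca-4,8,12-trienal; 19 ethyltriphenylphosphonium iodide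
Product: 23 (2Z,6E,10E)-2-iodo-7,11,15-trimethylhexadeca-2,6,10,14-tetraene, via ethylidene ylide 20 (not isolated), via 1-iodoethylphosphonium iodide 21 (not isolated), via iodoethylidene ylide 22 (not isolated)
Conditions: 19, n-BuLi, THF, 0 °C → rt; cannulate into I2, THF, −78 °C; NaN(SiMe3)2, −78 → −20 °C; 18, −78 °C → rt
Reagents that add atoms: iodine, II
Why: Stork–Zhao-type Wittig olefination: iodination of ylide 20 and deprotonation of salt 21 give the non-stabilised α-iodo ylide 22, whose kinetically controlled addition to 18 places the chain cis to iodine and so gives the Z alkenyl iodide.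

Step 9
Reactants: 23 (2Z,6E,10E)-2-iodo-7,11,15-trimethylhexadeca-2,6,10,14-tetraene; 12 (S)-α-(dimethylphenylsilyl) pinacol boronic ester
Product: 27 (9R)-9-(dimethylphenylsilyl)-2-methoxy-2,3-dihydrosqualene (silicon on C7 and methoxy on C4 in polypodane numbering), via alkenyllithium 24 (not isolated), via alkenylboronate complex 25 (not isolated), via beta-iodo boronic ester 26 (not isolated)
Conditions: 23 (1.3 equiv), t-BuLi (2.6 equiv), Et2O, −78 °C; 12, THF, −78 → 0 °C; I2 (1.3 equiv), THF, −78 °C; NaOMe, MeOH, −78 °C → rt; aq. Na2S2O3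
Reagents that add atoms: none
Why: Zweifel olefination: lithium–iodine exchange gives 24 with retention, 24 adds to boron (25), iodine activates the alkenyl π bond so that C7 migrates from boron to C8 with retention at C7 (26), and methoxide-induced anti elimination of boron and iodide inverts the alkene geometry, so the Z iodide delivers the E C8=C9 alkene and (S)-12 becomes (R)-27 with unchanged spatial arrangement (only the CIP ranking changes).

Step 10
Reactants: 27 (9R)-9-(dimethylphenylsilyl)-2-methoxy-2,3-dihydrosqualene
Product: 30 target (5S,9S,10S)-polypoda-7,13E,17E,21-tetraene, via C4 tertiary cation 28 (not isolated), via C8 beta-silyl cation 29 (not isolated)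
Conditions: slow addition of 27 to TiCl4 (5 equiv), 2,6-di-tert-butyl-4-methylpyridine (2 equiv), CH2Cl2 (final 2 mM), −78 °C; aq. NaHCO3
Reagents that add atoms: none
Why: Proposed new method: TiCl4 abstracts methoxide from the only ionisable site to give tertiary cation 28 without any proton source, C5 of the E C5=C10 alkene adds to C4 while C9 of the allylsilane adds to the developing C10 cation, and the resulting β-silyl cation 29 loses silicon to chloride, leaving the alkene at C7=C8. The closest known reaction types are the allylsilane-terminated cationic polyene cyclisation, the TiCl4-mediated tert-alkylation of allylsilanes and the tertiary ether/TiCl4/hindered pyridine initiation with allylsilane end-capping of living carbocationic polymerisation; new is their union with chirality transfer from an α-stereogenic allylsilane inside a bicyclisation. Ring A closes 6-endo-trig through a chair (C4–C5 bond) and ring B closes 6-endo-trig through a second chair (C9–C10 bond). C9 is set by anti SE2' attack, because only the fold that holds the (R)-C7–Si bond axial on the α face, parallel to the C8 p orbital and opposite the incoming C10, is hyperconjugatively assisted (there silicon meets only the axial hydrogens at C5 and C9); C10 and C5 follow from the chair–chair geometry and anti addition across the E C5=C10 alkene (trans fusion, β-methyl, α-H), and the E C8=C9 alkene places the C11 chain equatorial. The step needs chemoselectivity (C13=C14, C17=C18 and C21=C22 untouched, stop after two rings) and absolute facial selectivity: the first rests on aprotic initiation, the proton trap, high dilution and desilylation of 29 outrunning attack by C13=C14, the second on the C7 stereocentre, which is consumed as the alkene forms.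

Compound list
1 | methyl hex-5-ynoate | C#CCCCC(=O)OC | starting material
2 | hept-6-yn-2-one | C#CCCCC(C)=O | intermediate
3 | 2-methylhept-6-yn-2-ol | C#CCCCC(C)(C)O | intermediate
4 | 6-methoxy-6-methylhept-1-yne | C#CCCCC(C)(C)OC | intermediate
5 | oxirane | C1CO1 | starting material
6 | [(1E)-6-methoxy-2,6-dimethylhept-1-en-1-yl]dimethylalane | COC(C)(C)CCC/C(C)=C/[Al](C)C | intermediate
7 | lithium butyl[(1E)-6-methoxy-2,6-dimethylhept-1-en-1-yl]dimethylalanate | [Li+].COC(C)(C)CCC/C(C)=C/[Al-](C)(C)CCCC | intermediate
8 | (E)-8-methoxy-4,8-dimethylnon-3-en-1-ol | COC(C)(C)CCC/C(C)=C/CCO | intermediate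
9 | (E)-8-methoxy-4,8-dimethylnon-3-en-1-yl N,N-diisopropylcarbamate | COC(C)(C)CCC/C(C)=C/CCOC(=O)N(C(C)C)C(C)C | intermediate
10 | (1R,3E)-1-lithio-8-methoxy-4,8-dimethylnon-3-en-1-yl N,N-diisopropylcarbamate ((+)-sparteine complex) | COC(C)(C)CCC/C(C)=C/C[C@H](OC(=O)N(C(C)C)C(C)C)[Li] | intermediate
11 | lithium (R)-(α-carbamoyloxyalkyl)(dimethylphenylsilyl) pinacol boronate | [Li+].COC(C)(C)CCC/C(C)=C/C[C@H](OC(=O)N(C(C)C)C(C)C)[B-]1([Si](C)(C)c2ccccc2)OC(C)(C)C(C)(C)O1 | intermediate
12 | 2-[(1S,3E)-1-(dimethylphenylsilyl)-8-methoxy-4,8-dimethylnon-3-en-1-yl]-4,4,5,5-tetramethyl-1,3,2-dioxaborolane | COC(C)(C)CCC/C(C)=C/C[C@@H]([Si](C)(C)c1ccccc1)B1OC(C)(C)C(C)(C)O1 | intermediate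
13 | (2E,6E)-farnesyl bromide | CC(C)=CCC/C(C)=C/CC/C(C)=C/CBr | starting material
14 | tert-butyl acetate | CC(=O)OC(C)(C)C | starting material
15 | lithium enolate of tert-butyl acetate | [Li+].C=C([O-])OC(C)(C)C | intermediate
16 | tert-butyl (4E,8E)-5,9,13-trimethyltetradeca-4,8,12-trienoate | CC(C)=CCC/C(C)=C/CC/C(C)=C/CCC(=O)OC(C)(C)C | intermediate
17 | O-diisobutylaluminium O-tert-butyl hemiacetal of 18 | CC(C)=CCC/C(C)=C/CC/C(C)=C/CCC(OC(C)(C)C)O[Al](CC(C)C)CC(C)C | intermediate
18 | (4E,8E)-5,9,13-trimethyltetradeca-4,8,12-trienal | CC(C)=CCC/C(C)=C/CC/C(C)=C/CCC=O | intermediate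
19 | ethyltriphenylphosphonium iodide | CC[P+](c1ccccc1)(c1ccccc1)c1ccccc1.[I-] | starting material
20 | ethylidenetriphenylphosphorane | CC=P(c1ccccc1)(c1ccccc1)c1ccccc1 | intermediate
21 | (1-iodoethyl)triphenylphosphonium iodide | CC(I)[P+](c1ccccc1)(c1ccccc1)c1ccccc1.[I-] | intermediate
22 | (1-iodoethylidene)triphenylphosphorane | CC(I)=P(c1ccccc1)(c1ccccc1)c1ccccc1 | intermediate
23 | (2Z,6E,10E)-2-iodo-7,11,15-trimethylhexadeca-2,6,10,14-tetraene | CC(C)=CCC/C(C)=C/CC/C(C)=C/CC/C=C(\I)C | intermediate
24 | alkenyllithium from 23, lithium cis to the chain (geometry retained) | CC(C)=CCC/C(C)=C/CC/C(C)=C/CC/C=C(\[Li])C | intermediate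
25 | lithium alkenyl[(S)-α-silylalkyl] pinacol boronate, boron cis to C11 | [Li+].COC(C)(C)CCC/C(C)=C/C[C@@H]([Si](C)(C)c1ccccc1)[B-]1(OC(C)(C)C(C)(C)O1)/C(C)=C\CC/C=C(C)/CC/C=C(C)/CCC=C(C)C | intermediate
26 | C8-boryl C9-iodo adduct after the 1,2-shift (one of two facial isomers that converge on the same alkene) | COC(C)(C)CCC/C(C)=C/C[C@@H]([Si](C)(C)c1ccccc1)[C@](C)(B1OC(C)(C)C(C)(C)O1)[C@H](I)CC/C=C(C)/CC/C=C(C)/CCC=C(C)C | intermediate
27 | [(6E,9R,10E,14E,18E)-2-methoxy-2,6,10,15,19,23-hexamethyltetracosa-6,10,14,18,22-pentaen-9-yl]dimethyl(phenyl)silane | COC(C)(C)CCC/C(C)=C/C[C@@H]([Si](C)(C)c1ccccc1)/C(C)=C/CC/C=C(C)/CC/C=C(C)/CCC=C(C)C | intermediate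
28 | acyclic C4 tertiary carbocation | C[C+](C)CCC/C(C)=C/C[C@@H]([Si](C)(C)c1ccccc1)/C(C)=C/CC/C=C(C)/CC/C=C(C)/CCC=C(C)C | intermediate
29 | bicyclic C8 cation with axial 7α-silyl group | CC(C)=CCC/C(C)=C/CC/C(C)=C/CC[C@H]1[C+](C)[C@H]([Si](C)(C)c3ccccc3)C[C@H]2C(C)(C)CCC[C@]12C | intermediate
30 | (4aS,5S,8aS)-1,1,4a,6-tetramethyl-5-[(3E,7E)-4,8,12-trimethyltrideca-3,7,11-trien-1-yl]-1,2,3,4,4a,5,8,8a-octahydronaphthalene | CC(C)=CCC/C(C)=C/CC/C(C)=C/CC[C@H]1C(C)=CC[C@H]2C(C)(C)CCC[C@]12C | target

Total step count: 10. Longest linear sequence: 7 steps (steps 1–5, 9, 10, counted from 1). The second branch (steps 6–8) adds 3 steps before the union.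

Steps most likely to fail

1. Step 10.
 - Risk: ring A may close before the allylsilane engages. Facial control from C7 would then be lost and the cyclisation would become stepwise and unselective. Proton loss from the C4 or C10 cation and premature desilylation may also compete.
 - Fallback: it uses known chemistry, sets out from farnesyl bromide 13 and returns at target 30. It gives up the cyclisation and buys rings A and B.
 - Purchased (−)-drimenol F1 already holds the C7=C8 alkene and C5, C9 and C10 in the required configuration.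
 - F1 is converted with PhSSPh/Bu3P into drim-7-en-11-yl phenyl sulfide F2, which is oxidised chemoselectively at sulfur (H2O2, (NH4)6Mo7O24, EtOH) to sulfone F3.
 - Lithiation (n-BuLi, THF/DMPU, −78 °C) and alkylation with 13 forms the C11–C12 bond in sulfone F4. Its C11 epimers are of no consequence.
 - Reductive desulfonylation (sodium amalgam Na(Hg), Na2HPO4, MeOH) gives 30.

2. Step 9.
 - Risk: addition of the α-branched alkenyllithium, whose chain sits cis to lithium, to the crowded α-silyl boronic ester may be slow. Iodine may also attack the newly formed allylsilane or the polyene.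
 - Fallback: it sets out from 13 and 12 and returns at 27. It uses the geometrically opposite alkenyl partner and a stereoretentive, iodine-free elimination.
 - 13 is alkylated with 1-lithiobut-2-yne (but-2-yne, n-BuLi, TMEDA, THF) to give enyne F5.
 - Hydrozirconation with excess Cp2Zr(H)Cl moves zirconium to the alkyne carbon next to methyl, and iodinolysis gives the (2E)-iodide F6.
 - t-BuLi gives alkenyllithium F7, in which lithium is cis to hydrogen and therefore less shielded. F7 adds to 12 to form boronate complex F8.
 - PhSeCl at −78 °C triggers the 1,2-shift to the β-selanyl boronic ester F9.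
 - Oxidation with mCPBA at −78 °C induces syn elimination. This preserves the alkene geometry and gives the same E C8=C9 alkene in 27.

3. Step 8.
 - Risk: decomposition or deiodination of the iodo ylide may lower conversion, and kinetic control may erode so that Z selectivity falls.
 - Fallback: it sets out from aldehyde 18 and returns at alkenyllithium 24.
 - Ramirez olefination (CBr4, PPh3, CH2Cl2, 0 °C) gives the 1,1-dibromoalkene F10.
 - Negishi coupling (Me2Zn, PdCl2(DPEphos) cat., THF) replaces selectively the less hindered bromine trans to the chain and gives the (2Z)-bromide F11.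
 - Bromine–lithium exchange with t-BuLi (Et2O, −78 °C) gives 24 with retention.

Further compounds
F1 | step 10 | (−)-drimenol | OC[C@H]1C(C)=CC[C@H]2C(C)(C)CCC[C@]12C
F2 | step 10 | drim-7-en-11-yl phenyl sulfide | C(Sc1ccccc1)[C@H]1C(C)=CC[C@H]2C(C)(C)CCC[C@]12C
F3 | step 10 | drim-7-en-11-yl phenyl sulfone | C(S(=O)(=O)c1ccccc1)[C@H]1C(C)=CC[C@H]2C(C)(C)CCC[C@]12C
F4 | step 10 | 11-(phenylsulfonyl)polypoda-7,13E,17E,21-tetraene (C11 epimers) | CC(C)=CCC/C(C)=C/CC/C(C)=C/CC(S(=O)(=O)c1ccccc1)[C@H]1C(C)=CC[C@H]2C(C)(C)CCC[C@]12C
F5 | step 9 | (6E,10E)-7,11,15-trimethylhexadeca-6,10,14-trien-2-yne | CC(C)=CCC/C(C)=C/CC/C(C)=C/CCC#CC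
F6 | step 9 | (2E,6E,10E)-2-iodo-7,11,15-trimethylhexadeca-2,6,10,14-tetraene | CC(C)=CCC/C(C)=C/CC/C(C)=C/CC/C=C(/I)C
F7 | step 9 | alkenyllithium from F6, lithium trans to the chain | CC(C)=CCC/C(C)=C/CC/C(C)=C/CC/C=C(/[Li])C
F8 | step 9 | lithium alkenyl[(S)-α-silylalkyl] pinacol boronate, boron trans to C11 | [Li+].COC(C)(C)CCC/C(C)=C/C[C@@H]([Si](C)(C)c1ccccc1)[B-]1(OC(C)(C)C(C)(C)O1)/C(C)=C/CC/C=C(C)/CC/C=C(C)/CCC=C(C)C
F9 | step 9 | C8-boryl C9-phenylselanyl adduct (one of two convergent facial isomers) | COC(C)(C)CCC/C(C)=C/C[C@@H]([Si](C)(C)c1ccccc1)[C@](C)(B1OC(C)(C)C(C)(C)O1)[C@@H]([Se]c1ccccc1)CC/C=C(C)/CC/C=C(C)/CCC=C(C)C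
F10 | step 8 | (5E,9E)-1,1-dibromo-6,10,14-trimethylpentadeca-1,5,9,13-tetraene | CC(C)=CCC/C(C)=C/CC/C(C)=C/CCC=C(Br)Br
F11 | step 8 | (2Z,6E,10E)-2-bromo-7,11,15-trimethylhexadeca-2,6,10,14-tetraene | CC(C)=CCC/C(C)=C/CC/C(C)=C/CC/C=C(\Br)C
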